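Compound numbers are those fixed in the steps and in the list that follows them.

## Analysis of the target

Target 24 is an isoflavanone: a chroman-4-one (benzo ring A fused to pyranone ring C) that carries aryl ring B on C3. Ring A has one free hydroxyl at C7, para to the C4 carbonyl through C4a. Ring B is 1,2,4,5-tetrasubstituted, with a free hydroxyl at C2', a methoxy group at C4' and a prenyl (3-methylbut-2-enyl) group at C5'. The only stereocentre is C3, of S configuration. It is α to the C4 ketone and benzylic to ring B, so it has no partner stereocentre to be related to and is lost by enolisation in acid or base. The sensitive groups are the prenyl alkene (protic acid, electrophilic halogen, carbenes, hydrogenation), the two phenols (oxidants), and the 2'-hydroxyl, which closes onto C4 to give a pterocarpan whenever C4 stands at the alcohol level under acid. The difficulty is therefore twofold: ring B must be placed at C3 and not at C2, and C3 must be set and then kept through every later operation. The strategy rests on one feature of ring C: C3 is the only atom between C2 (the OCH2 carbon) and C4 (the carbonyl carbon). If C3 and its aryl group are taken out, O1, C2, C4, C4a and C8a form the five-membered ring of a benzofuran-3-one, so ring C is that ring with one aryl-bearing carbon inserted.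

## Retrosynthetic reasoning

**24 from 22.** The two O–CH2 bonds of the formal protecting groups are cut last. The phenols cannot pass through the oxidation of C4, the carbene chemistry or the amidine chemistry, and the 2'-oxygen must stay blocked while C4 is an alcohol. The forward step has to free two aryl formals without protic acid or base reaching C3–H and without touching the prenyl group.

**22 from 21, and 21 from 19.** The C3 stereocentre is traced back to the flat isoflavone 19. A conjugate reduction alone cannot hold C3, because the resulting ketone racemises under the reducing conditions. That lability becomes useful if reduction is carried one stage further: the racemising ketone 20 is funnelled by dynamic kinetic resolution into the cis alcohol 21, in which C3 is no longer acidic. Re-oxidation of C4 then returns ketone 22. The forward steps must deliver the 3,4-cis (3S,4S) alcohol and then oxidise it under non-enolising conditions.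

**19 from 17 and 18.** The aryl C5'–CH2 bond is cut, which is a Stille coupling in the forward sense. It is cut at this point because the prenyl alkene would not survive the hypochlorite and the electrophilic carbene used earlier. A bromine atom stands in for it, introduced where all directing effects agree.

**17 from 3 and 13.** The bonds C2–C3 and C3–C4 are cut, which removes C3 together with ring B and contracts ring C to the furan ring of 3. The removed carbon is the arylchlorocarbene 14, stored as diazirine 13. This gives ring C and the position of ring B in one operation, with the regiochemistry fixed by connectivity, from two simple aromatic building blocks and with no stereochemistry at stake. The forward reaction has to achieve cyclopropanation of the enol ether double bond (15), ring opening with loss of chloride (16) and loss of the silyl group.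

**3 from 2, and 2 from 1.** The O–Si bond of the enol ether and the O–CH2 bond of the ring A formal are cut. Enolisation of 2 is easy because it makes the furan aromatic.

**13 from 11, 9, 6, 5 and 4.** The N=N bond of the diazirine is made by oxidation of amidinium salt 11 (Graham reaction). The amidine comes from nitrile 9, the nitrile from aldehyde 6, and 6 from 4 by bromination to 5 and protection. Each of these is a functional group change on one carbon, so the whole ring B branch is reliable chemistry.

## Alternatives that were turned down

**Alternative 1: Stetter closure onto a ring B quinone methide.**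
- Disconnection: the C3–C4 bond. C4 is an aldehyde carbon on ring A, the O1–C2 ether is already in place, and C3 is the exocyclic carbon of an ortho-quinone methide on ring B.
- Forward key step: base removes the sulfinate leaving group from sulfone aldehyde A2 and unveils quinone methide A3. A chiral triazolium-derived carbene turns the aldehyde into a Breslow intermediate, which adds to the methide carbon and closes ring C to give isoflavanone A1.
- For: it sets C3 in the ring-forming C–C bond step at the final oxidation level, the 2'-hydroxyl appears unprotected by design, and only one silyl group remains to be removed. On these points it is stronger than the chosen route, which needs a reduction and a re-oxidation.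
- Against: the new stereocentre is α to the new ketone and benzylic, and it is formed in the basic medium needed for the carbene and for A3, which are the conditions that racemise it. A3 can also tautomerise to a styrene or oligomerise, and A2 (a benzylic sulfone next to an ether, with the prenyl group present) is no shorter to make than isoflavone 17.
- Comparison: the chosen route creates C3 under conditions that exploit its lability and afterwards exposes it only to non-basic reagents.

**Alternative 2: oxa-Povarov annulation, then C4 oxidation.**
- Disconnection: the bonds C2–C3 and C4–C4a. Ring C is assembled from aryloxymethyl acetate A5 (ring A, O1 and C2) and enol silane A6 (ring B, C3 and C4).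
- Forward key step: a chiral imidodiphosphorimidate acid ionises A5. The cation adds to the β-carbon of A6 and sets C3, and ring A then attacks the silyloxocarbenium carbon para to its silyloxy group to give the 3,4-trans isoflavan A4. Removal of the silyl group at C4, oxidation and global desilylation follow.
- For: it is convergent, forms two C–C bonds, ring C and the stereocentre in one catalytic step, avoids a diazirine and carries the prenyl group from the start. Its all-silyl protection allows a fluoride endgame. On convergence it is stronger.
- Against: the prenyl alkene and the electron-rich ring B compete as π-nucleophiles for the cation under a very strong acid. The C4 benzylic silyl ether, which has a para oxygen donor, can ionise and eliminate to an isoflavene, which erases C3. Facial control over an unsubstituted oxocarbenium ion is not secured by close analogy. Three steps still follow, including the same oxidation next to a labile C3.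
- Comparison: the redox detour is the same as in the chosen route. The chosen route puts its unproven step where it makes the achiral, robust compound 17, so failure there costs no stereochemistry. Here the unproven step is also the only stereo-defining one.

**Alternative 3: oxa-Michael closure with enantioselective protonation.**
- Disconnection: the O1–C2 bond. The precursor is the α-methylene deoxybenzoin A8 with a free ring A phenol.
- Forward key step: a chiral phosphoric acid activates the enone, the phenol adds 6-endo-trig to the CH2 terminus, and the resulting enol is protonated at C3 under catalyst control to give A7, which is identical with compound 22.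
- For: it is the shortest path. A8 comes from a deoxybenzoin by methylenation, no reduction and oxidation are needed, and it reaches 22 without a diazirine. In step economy it is clearly stronger.
- Against: the stereocentre is made by proton transfer to the same enol through which the product racemises, and the acid that makes it can re-enolise it. 2-Hydroxyaryl vinyl ketones such as A8 cyclise on their own, which gives racemic background product, and they dimerise or polymerise. The final deprotection problem is unchanged.
- Comparison: the chosen route offers a stereo-defining step whose sense and level are established for this exact substrate class (isoflavone to cis-isoflavan-4-ol), and a modular assembly in which the position of ring B cannot be wrong.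

Key step: step 8

## Route

Assumption: the stereocentre of the target is read as (3S), and the (S,S)-configured ruthenium catalyst is taken to show its usual sense of induction for benzo-fused aryl ketones (4S); with cis-selective dynamic resolution this gives (3S).

Step 1
Reactants: 1 6-hydroxybenzofuran-3(2H)-one
Product: 2 6-(methoxymethoxy)benzofuran-3(2H)-one
Conditions: MOMCl, i-Pr2NEt, CH2Cl2, 0 °C to rt
Reagents that add atoms: chloromethyl methyl ether, COCCl
Why: Williamson-type O-alkylation with an α-chloro ether; the 6-hydroxyl, para to the ketone, is the most acidic site, so the hindered amine ionises it in preference to C2–H, and the formal is inert to the basic, oxidative and reductive steps that follow.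

Step 2
Reactants: 2 6-(methoxymethoxy)benzofuran-3(2H)-one
Product: 3 6-(methoxymethoxy)-3-(triisopropylsilyloxy)benzofuran
Conditions: TIPSOTf, Et3N, CH2Cl2, −78 °C to 0 °C; chromatography on Et3N-treated silica
Reagents that add atoms: triisopropylsilyl trifluoromethanesulfonate, CC(C)[Si](OS(=O)(=O)C(F)(F)F)(C(C)C)C(C)C
Why: Soft enolisation and O-silylation of a ketone with a silyl triflate and a tertiary amine; enolisation is easy because it makes the furan ring aromatic, and the hindered triflate in excess amine should leave the aryl formal alone at this temperature. The triisopropylsilyl enol ether is robust enough for chromatography and for the heating in step 8.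

Step 3
Reactants: 4 2-hydroxy-4-methoxybenzaldehyde
Product: 5 5-bromo-2-hydroxy-4-methoxybenzaldehyde
Conditions: Br2, AcOH, rt
Reagents that add atoms: bromine, BrBr
Why: Electrophilic aromatic bromination; C5 is para to the hydroxyl, ortho to the methoxy group and meta to the aldehyde, so all three substituents direct there, while C3 between the two oxygens is hindered.

Step 4
Reactants: 5 5-bromo-2-hydroxy-4-methoxybenzaldehyde
Product: 6 5-bromo-4-methoxy-2-(methoxymethoxy)benzaldehyde
Conditions: MOMCl, i-Pr2NEt, CH2Cl2, 0 °C to 40 °C
Reagents that add atoms: chloromethyl methyl ether, COCCl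
Why: O-alkylation of the phenoxide as in step 1; the hydrogen-bonded ortho-hydroxy aldehyde reacts more slowly, hence the gentle heating, and the formal is chosen because it withstands the amide base and the hypochlorite to come.

Step 5
Reactants: 6 5-bromo-4-methoxy-2-(methoxymethoxy)benzaldehyde
Product: 9 5-bromo-4-methoxy-2-(methoxymethoxy)benzonitrile, via aldimine 7 (not isolated), via N-iodoaldimine 8 (not isolated)
Conditions: I2, aq NH3, THF, rt
Reagents that add atoms: ammonia, N
Why: Oxidative conversion of an aldehyde into a nitrile: condensation with ammonia gives aldimine 7, N-iodination gives 8, and loss of HI gives the nitrile. The medium stays basic, so the formal is safe, and aryl ethers are not iodinated under these conditions.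

Step 6
Reactants: 9 5-bromo-4-methoxy-2-(methoxymethoxy)benzonitrile
Product: 11 5-bromo-4-methoxy-2-(methoxymethoxy)benzamidinium chloride, via lithium N,N'-bis(trimethylsilyl)amidinate 10 (not isolated)
Conditions: LiN(SiMe3)2, THF, 0 °C to rt; then MeOH, NH4Cl, 0 °C
Reagents that add atoms: lithium bis(trimethylsilyl)amide, [Li+].C[Si](C)(C)[N-][Si](C)(C)C; ammonium chloride, [NH4+].[Cl-]
Why: Addition of the silylamide to the nitrile gives the disilylated amidinate 10 after a 1,3-silyl shift; methanolysis of the N–Si bonds and proton transfer from NH4Cl then give the amidinium chloride with loss of ammonia. This replaces the strong acid of the usual work-up and so spares the formal.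

Step 7
Reactants: 11 5-bromo-4-methoxy-2-(methoxymethoxy)benzamidinium chloride
Product: 13 3-[5-bromo-4-methoxy-2-(methoxymethoxy)phenyl]-3-chloro-3H-diazirine, via N,N'-dichloroamidine 12 (not isolated)
Conditions: LiCl, DMSO, aq NaOCl (NaCl-saturated), pentane, 0 °C to rt, dark
Reagents that add atoms: sodium hypochlorite, [Na+].[O-]Cl
Why: Graham reaction: two N-chlorinations give 12, base closes the N–N bond with loss of chloride, and chloride returns at carbon to give the 3-chloro-3H-diazirine, with LiCl keeping the chloride concentration high. At the high pH of hypochlorite the arene should not be chlorinated, since the only free activated ring position is flanked by two alkoxy groups. The product is taken into pentane as it forms and kept cold and dark, because donor-substituted aryl chlorodiazirines are labile.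

Step 8
Reactants: 3 6-(methoxymethoxy)-3-(triisopropylsilyloxy)benzofuran; 13 3-[5-bromo-4-methoxy-2-(methoxymethoxy)phenyl]-3-chloro-3H-diazirine
Product: 17 5'-bromo-4'-methoxy-7,2'-bis(methoxymethoxy)isoflavone, via arylchlorocarbene 14 (not isolated), via chlorocyclopropane adduct 15 (not isolated), via 4-silyloxybenzopyrylium chloride 16 (not isolated)
Conditions: 3 (2.5 equiv, high concentration), Na2CO3, MeCN, 55 °C, dark; aq NaHCO3 work-up
Reagents that add atoms: none
Why: Proposed new method: thermal loss of N2 from 13 gives the singlet arylchlorocarbene 14, which as an electrophile should add [2+1] to the C2=C3 enol ether bond of 3 to give chlorocyclopropane 15; ionisation of chloride with disrotatory cleavage of the old C2–C3 bond (cyclopropyl-to-allyl cation opening, helped by the ring oxygen, the silyloxy group and the aromaticity of the cation) gives the benzopyrylium chloride 16, from which chloride takes the silyl group to leave the pyranone. The closest known reaction types are the Ciamician–Dennstedt-type one-carbon insertion of arylchlorocarbenes from chlorodiazirines into indoles and pyrroles and the halocarbene ring expansion of cyclic silyl enol ethers to 2-haloenones; neither has been shown on the enol ether of a benzofuran-3-one. Ring C is closed not by cyclisation but by expansion of the furan ring: a [2+1] cycloaddition followed by a two-electron electrocyclic opening forms C2–C3 and C3–C4 (isoflavone numbering) and breaks the bond that joined the carbons which become C2 and C4. No stereocentre is created, and those of 15 are lost on opening. The diastereomer of 15 with chloride syn to the furan ring can open directly in the allowed sense; the other should ionise first, which the ortho and para alkoxy groups of ring B make easy, so both should converge on 16. The step needs chemoselectivity for the enol ether bond over the arenes, over the C–H bonds of the ortho OCH2O group and over carbene dimerisation; the silyloxy and ring-oxygen donors make C2=C3 by far the most nucleophilic π bond present, and 3 is used in excess and at high concentration so that the bimolecular addition outruns intramolecular insertion. The position of ring B at C3 follows from connectivity, because the carbene carbon ends up between the former C2 and C3 of the benzofuran. Na2CO3 keeps the medium free of HCl so that the formals and 3 survive, and any 16 that remains is hydrolysed to 17 on aqueous work-up.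

Step 9
Reactants: 17 5'-bromo-4'-methoxy-7,2'-bis(methoxymethoxy)isoflavone; 18 tributyl(3-methylbut-2-enyl)stannane
Product: 19 4'-methoxy-7,2'-bis(methoxymethoxy)-5'-(3-methylbut-2-enyl)isoflavone
Conditions: Pd(PPh3)4 (5 mol %), DMF, 100 °C
Reagents that add atoms: none
Why: Stille coupling: oxidative addition of zerovalent palladium into the aryl–Br bond, transmetalation of the allylic stannane and reductive elimination at the less hindered terminus of the η3-prenyl ligand should give the linear prenyl arene. The chromone, the formals and the methyl ether are inert under these neutral conditions.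

Step 10
Reactants: 19 4'-methoxy-7,2'-bis(methoxymethoxy)-5'-(3-methylbut-2-enyl)isoflavone
Product: 21 (3S,4S)-4'-methoxy-7,2'-bis(methoxymethoxy)-5'-(3-methylbut-2-enyl)isoflavan-4-ol, via racemic isoflavanone 20 (not isolated)
Conditions: RuCl(p-cymene)[(S,S)-TsDPEN] (2 mol %), HCO2H/Et3N (5:2), EtOAc, 40 °C
Reagents that add atoms: none
Why: Noyori-type asymmetric transfer hydrogenation with dynamic kinetic resolution: the ruthenium hydride first reduces C2=C3 by conjugate addition to give racemic 20, which should epimerise at C3 through its enol in the formate/amine buffer faster than its carbonyl is reduced. The (S,S) catalyst sets C4 as (S), the sense it shows for 4-chromanone and related benzo-fused aryl ketones, and it reduces only the enantiomer of 20 in which hydride reaches C4 anti to the 3-aryl group, so C3 is set as (S) relative to C4 (3,4-cis). The isolated trisubstituted alkene of the prenyl group and the formals are not touched.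

Step 11
Reactants: 21 (3S,4S)-4'-methoxy-7,2'-bis(methoxymethoxy)-5'-(3-methylbut-2-enyl)isoflavan-4-ol
Product: 22 (3S)-4'-methoxy-7,2'-bis(methoxymethoxy)-5'-(3-methylbut-2-enyl)isoflavanone
Conditions: Dess–Martin periodinane, NaHCO3, CH2Cl2, 0 °C to rt; cold non-basic work-up, filtration through silica
Reagents that add atoms: none
Why: Dess–Martin oxidation of the benzylic secondary alcohol; ligand exchange at iodine and intramolecular removal of the carbinol hydrogen need no base strong enough to enolise the product, and solid NaHCO3 takes up the acetic acid, so C3 should keep its configuration. The 2'-oxygen is still protected, so 21 cannot close to a pterocarpan.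

Step 12
Reactants: 22 (3S)-4'-methoxy-7,2'-bis(methoxymethoxy)-5'-(3-methylbut-2-enyl)isoflavanone
Product: 24 (3S)-7,2'-dihydroxy-4'-methoxy-5'-(3-methylbut-2-enyl)isoflavanone, via bis(bromomethyl) ether 23 (not isolated)
Conditions: Me2BBr, CH2Cl2, −78 °C; then THF/sat. aq NaHCO3, −78 °C to 0 °C
Reagents that add atoms: none
Why: Cleavage of methoxymethyl ethers with a dialkylboron bromide: boron binds the methoxy oxygen and bromide takes the methylene carbon to give the bromomethyl ethers 23 and MeOBMe2, and bicarbonate hydrolysis of 23 releases the phenols and formaldehyde. The reaction runs at −78 °C without protic acid or base, so enolisation at C3 and addition to the prenyl alkene should not compete, and the aryl methyl ether needs far higher temperatures to react.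

## Compound list

1 | 6-hydroxybenzofuran-3(2H)-one | O=C1COc2cc(O)ccc12 | starting material
2 | 6-(methoxymethoxy)benzofuran-3(2H)-one | COCOc1ccc2C(=O)COc2c1 | intermediate
3 | 6-(methoxymethoxy)-3-(triisopropylsilyloxy)benzofuran | COCOc1ccc2c(O[Si](C(C)C)(C(C)C)C(C)C)coc2c1 | intermediate
4 | 2-hydroxy-4-methoxybenzaldehyde | COc1ccc(C=O)c(O)c1 | starting material
5 | 5-bromo-2-hydroxy-4-methoxybenzaldehyde | COc1cc(O)c(C=O)cc1Br | intermediate
6 | 5-bromo-4-methoxy-2-(methoxymethoxy)benzaldehyde | COCOc1cc(OC)c(Br)cc1C=O | intermediate
7 | 1-[5-bromo-4-methoxy-2-(methoxymethoxy)phenyl]methanimine (aldimine) | COCOc1cc(OC)c(Br)cc1C=N | intermediate (not isolated)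
8 | N-iodo-1-[5-bromo-4-methoxy-2-(methoxymethoxy)phenyl]methanimine (N-iodoaldimine) | COCOc1cc(OC)c(Br)cc1C=NI | intermediate (not isolated)
9 | 5-bromo-4-methoxy-2-(methoxymethoxy)benzonitrile | COCOc1cc(OC)c(Br)cc1C#N | intermediate
10 | lithium N,N'-bis(trimethylsilyl)-5-bromo-4-methoxy-2-(methoxymethoxy)benzamidinate | [Li+].COCOc1cc(OC)c(Br)cc1C(=N[Si](C)(C)C)[N-][Si](C)(C)C | intermediate (not isolated)
11 | 5-bromo-4-methoxy-2-(methoxymethoxy)benzamidinium chloride | COCOc1cc(OC)c(Br)cc1C(N)=[NH2+].[Cl-] | intermediate
12 | N,N'-dichloro-5-bromo-4-methoxy-2-(methoxymethoxy)benzamidine | COCOc1cc(OC)c(Br)cc1C(=NCl)NCl | intermediate (not isolated)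
13 | 3-[5-bromo-4-methoxy-2-(methoxymethoxy)phenyl]-3-chloro-3H-diazirine | COCOc1cc(OC)c(Br)cc1C1(Cl)N=N1 | intermediate
14 | [5-bromo-4-methoxy-2-(methoxymethoxy)phenyl]chlorocarbene | COCOc1cc(OC)c(Br)cc1[C]Cl | intermediate (not isolated)
15 | 1-[5-bromo-4-methoxy-2-(methoxymethoxy)phenyl]-1-chloro-4-(methoxymethoxy)-6b-(triisopropylsilyloxy)-1a,6b-dihydro-1H-cyclopropa[b][1]benzofuran (racemic, both C1 epimers) | COCOc1ccc2c(c1)OC1C(Cl)(c3cc(Br)c(OC)cc3OCOC)C21O[Si](C(C)C)(C(C)C)C(C)C | intermediate (not isolated)
16 | 3-[5-bromo-4-methoxy-2-(methoxymethoxy)phenyl]-7-(methoxymethoxy)-4-(triisopropylsilyloxy)chromenylium chloride | COCOc1ccc2c(c1)[o+]cc(-c1cc(Br)c(OC)cc1OCOC)c2O[Si](C(C)C)(C(C)C)C(C)C.[Cl-] | intermediate (not isolated)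
17 | 5'-bromo-4'-methoxy-7,2'-bis(methoxymethoxy)isoflavone | COCOc1ccc2c(c1)occ(-c1cc(Br)c(OC)cc1OCOC)c2=O | intermediate
18 | tributyl(3-methylbut-2-enyl)stannane | CCCC[Sn](CCCC)(CCCC)CC=C(C)C | starting material
19 | 4'-methoxy-7,2'-bis(methoxymethoxy)-5'-(3-methylbut-2-enyl)isoflavone | COCOc1ccc2c(c1)occ(-c1cc(CC=C(C)C)c(OC)cc1OCOC)c2=O | intermediate
20 | rac-4'-methoxy-7,2'-bis(methoxymethoxy)-5'-(3-methylbut-2-enyl)isoflavanone | COCOc1ccc2c(c1)OCC(c1cc(CC=C(C)C)c(OC)cc1OCOC)C2=O | intermediate (not isolated)
21 | (3S,4S)-4'-methoxy-7,2'-bis(methoxymethoxy)-5'-(3-methylbut-2-enyl)isoflavan-4-ol (3,4-cis) | COc1cc(OCOC)c([C@H]2COc3cc(OCOC)ccc3[C@H]2O)cc1CC=C(C)C | intermediate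
22 | (3S)-4'-methoxy-7,2'-bis(methoxymethoxy)-5'-(3-methylbut-2-enyl)isoflavanone | COc1cc(OCOC)c([C@H]2COc3cc(OCOC)ccc3C2=O)cc1CC=C(C)C | intermediate
23 | (3S)-7-(bromomethoxy)-3-[2-(bromomethoxy)-4-methoxy-5-(3-methylbut-2-enyl)phenyl]chroman-4-one | COc1cc(OCBr)c([C@H]2COc3cc(OCBr)ccc3C2=O)cc1CC=C(C)C | intermediate (not isolated)
24 | (3S)-7-hydroxy-3-[2-hydroxy-4-methoxy-5-(3-methylbut-2-enyl)phenyl]chroman-4-one (CNP0227207.1) | COc1cc(O)c([C@H]2COc3cc(O)ccc3C2=O)cc1CC=C(C)C | target

## Step count and least certain steps

Total: 12 steps. Longest linear sequence: 10 steps (steps 3 to 12, from 4); the ring A branch joins after 2 steps.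

**Step 8 (key step).**
- What may go wrong: the carbene may be consumed before it meets the enol ether, by insertion into the C–H bonds of the neighbouring OCH2O group, by ylide formation at its oxygen atoms or by dimerisation. Proton transfer in a first-formed zwitterion may give substitution at C2 of the benzofuran instead of the cyclopropane. The cyclopropane epimer with chloride anti to the furan ring may ionise too slowly and decompose by another path.
- Fallback (known chemistry, oxidative chalcone rearrangement), setting out from 6 and coming back at 17: commercially available 2,4-dihydroxyacetophenone is protected at its non-chelated hydroxyl (MOMCl, K2CO3, acetone) to give 1-[2-hydroxy-4-(methoxymethoxy)phenyl]ethanone F1. Claisen–Schmidt condensation of F1 with 6 (KOH, EtOH, rt) gives the chalcone (E)-3-[5-bromo-4-methoxy-2-(methoxymethoxy)phenyl]-1-[2-hydroxy-4-(methoxymethoxy)phenyl]prop-2-en-1-one F2. Tl(NO3)3·3H2O in MeOH/HC(OMe)3 brings about the oxidative 1,2-shift of the electron-rich ring B aryl group and gives the acetal 2-[5-bromo-4-methoxy-2-(methoxymethoxy)phenyl]-1-[2-hydroxy-4-(methoxymethoxy)phenyl]-3,3-dimethoxypropan-1-one F3. Mild acid (pyridinium p-toluenesulfonate, MeOH, 50 °C) then closes ring C from the ring A phenol with loss of two molecules of methanol and gives 17; any formal lost at this point is put back with MOMCl/i-Pr2NEt.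

**Step 7.**
- What may go wrong: chlorination of the donor-rich ring at the position between the two alkoxy groups, hydrolysis of the amidine, or loss of the diazirine through ionisation of its C–Cl bond during isolation.
- Fallback, setting out from 3 and coming back at 17, which keeps the ring expansion but takes the inserted carbon from bromoform and brings in ring B afterwards: dibromocarbene (CHBr3, KOt-Bu, pentane, −20 °C to rt) should add to 3, and the adduct should open as in step 8 to give 3-bromo-7-(methoxymethoxy)-4H-chromen-4-one F4. Commercially available 2-bromo-5-methoxyphenol is protected (MOMCl, i-Pr2NEt) to give 1-bromo-4-methoxy-2-(methoxymethoxy)benzene F5. Bromine–lithium exchange and borylation (n-BuLi, THF, −78 °C; B(Oi-Pr)3; aqueous work-up) give [4-methoxy-2-(methoxymethoxy)phenyl]boronic acid F6. Suzuki–Miyaura coupling of F4 with F6 (Pd(PPh3)4, Na2CO3, dimethoxyethane/water, 80 °C) gives 4'-methoxy-7,2'-bis(methoxymethoxy)isoflavone F7. Bromination with N-bromosuccinimide (MeCN, 0 °C), para to the 2'-oxygen and ortho to the methoxy group, gives 17.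

**Step 9.**
- What may go wrong: allylic transposition during transmetalation or reductive elimination, leading to the branched 1,1-dimethylallyl isomer; migration of the double bond into conjugation; or slow oxidative addition into the electron-rich aryl bromide.
- Fallback, setting out from 17 and coming back at 19: Stille coupling with allyltributylstannane (Pd(PPh3)4, DMF, 90 °C), which has no regiochemical ambiguity, gives 5'-allyl-4'-methoxy-7,2'-bis(methoxymethoxy)isoflavone F8. Cross-metathesis with 2-methylbut-2-ene (second-generation Grubbs catalyst, CH2Cl2, 40 °C) turns the allyl group into the prenyl group of 19; the electron-poor chromone double bond does not take part.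

**Step 10.**
- What may go wrong: incomplete dynamic resolution, if epimerisation at C3 of the hindered, ortho-substituted ketone is slower than its reduction; this would lower the cis selectivity and the enantiomeric purity.
- Fallback, setting out from 19 and coming back at 22 (steps 10 and 11 are bypassed): conjugate reduction with LiBH(s-Bu)3 (THF, −78 °C) and trapping of the enolate with Me3SiCl give the silyl enol ether 4'-methoxy-7,2'-bis(methoxymethoxy)-5'-(3-methylbut-2-enyl)-4-(trimethylsilyloxy)isoflav-3-ene F9. Catalytic enantioselective protonation of F9 with a binaphthol-derived chiral N-triflyl thiophosphoramide and phenol as the stoichiometric proton source (toluene, −78 °C) gives 22; the catalyst enantiomer is chosen to give (3S).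

**Step 12.**
- What may go wrong: loss of configuration at C3 through enolisation during deprotection or work-up, or addition of HBr to the prenyl group.
- Fallback, setting out from 19 and coming back at 24, which exchanges the formals for silyl ethers before the stereocentre exists: the formals are removed at the achiral stage (HCl, MeOH/THF, 50 °C) to give 7,2'-dihydroxy-4'-methoxy-5'-(3-methylbut-2-enyl)isoflavone F10. Silylation (t-BuMe2SiCl, imidazole, DMF) gives 7,2'-bis(tert-butyldimethylsilyloxy)-4'-methoxy-5'-(3-methylbut-2-enyl)isoflavone F11. Transfer hydrogenation as in step 10 gives (3S,4S)-7,2'-bis(tert-butyldimethylsilyloxy)-4'-methoxy-5'-(3-methylbut-2-enyl)isoflavan-4-ol F12. Oxidation as in step 11 gives (3S)-7,2'-bis(tert-butyldimethylsilyloxy)-4'-methoxy-5'-(3-methylbut-2-enyl)isoflavanone F13. Weakly acidic fluoride (KHF2, MeOH, rt) then frees both phenols and gives 24.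

## Further compounds

F1 | step 8 | 1-[2-hydroxy-4-(methoxymethoxy)phenyl]ethanone | CC(=O)c1ccc(OCOC)cc1O
F2 | step 8 | (E)-3-[5-bromo-4-methoxy-2-(methoxymethoxy)phenyl]-1-[2-hydroxy-4-(methoxymethoxy)phenyl]prop-2-en-1-one | COCOc1ccc(C(=O)/C=C/c2cc(Br)c(OC)cc2OCOC)c(O)c1
F3 | step 8 | 2-[5-bromo-4-methoxy-2-(methoxymethoxy)phenyl]-1-[2-hydroxy-4-(methoxymethoxy)phenyl]-3,3-dimethoxypropan-1-one (racemic) | COCOc1ccc(C(=O)C(C(OC)OC)c2cc(Br)c(OC)cc2OCOC)c(O)c1
F4 | step 7 | 3-bromo-7-(methoxymethoxy)-4H-chromen-4-one | COCOc1ccc2c(c1)occ(Br)c2=O
F5 | step 7 | 1-bromo-4-methoxy-2-(methoxymethoxy)benzene | COCOc1cc(OC)ccc1Br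
F6 | step 7 | [4-methoxy-2-(methoxymethoxy)phenyl]boronic acid | COCOc1cc(OC)ccc1B(O)O
F7 | step 7 | 4'-methoxy-7,2'-bis(methoxymethoxy)isoflavone | COCOc1ccc2c(c1)occ(-c1ccc(OC)cc1OCOC)c2=O
F8 | step 9 | 5'-allyl-4'-methoxy-7,2'-bis(methoxymethoxy)isoflavone | COCOc1ccc2c(c1)occ(-c1cc(CC=C)c(OC)cc1OCOC)c2=O
F9 | step 10 | 4'-methoxy-7,2'-bis(methoxymethoxy)-5'-(3-methylbut-2-enyl)-4-(trimethylsilyloxy)isoflav-3-ene | COCOc1ccc2c(c1)OCC(c1cc(CC=C(C)C)c(OC)cc1OCOC)=C2O[Si](C)(C)C
F10 | step 12 | 7,2'-dihydroxy-4'-methoxy-5'-(3-methylbut-2-enyl)isoflavone | COc1cc(O)c(-c2coc3cc(O)ccc3c2=O)cc1CC=C(C)C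
F11 | step 12 | 7,2'-bis(tert-butyldimethylsilyloxy)-4'-methoxy-5'-(3-methylbut-2-enyl)isoflavone | COc1cc(O[Si](C)(C)C(C)(C)C)c(-c2coc3cc(O[Si](C)(C)C(C)(C)C)ccc3c2=O)cc1CC=C(C)C
F12 | step 12 | (3S,4S)-7,2'-bis(tert-butyldimethylsilyloxy)-4'-methoxy-5'-(3-methylbut-2-enyl)isoflavan-4-ol | COc1cc(O[Si](C)(C)C(C)(C)C)c([C@H]2COc3cc(O[Si](C)(C)C(C)(C)C)ccc3[C@H]2O)cc1CC=C(C)C
F13 | step 12 | (3S)-7,2'-bis(tert-butyldimethylsilyloxy)-4'-methoxy-5'-(3-methylbut-2-enyl)isoflavanone | COc1cc(O[Si](C)(C)C(C)(C)C)c([C@H]2COc3cc(O[Si](C)(C)C(C)(C)C)ccc3C2=O)cc1CC=C(C)C
A1 | alternative 1 | (3S)-2'-hydroxy-4'-methoxy-5'-(3-methylbut-2-enyl)-7-(triisopropylsilyloxy)isoflavanone | COc1cc(O)c([C@H]2COc3cc(O[Si](C(C)C)(C(C)C)C(C)C)ccc3C2=O)cc1CC=C(C)C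
A2 | alternative 1 | 2-{2-[2-hydroxy-4-methoxy-5-(3-methylbut-2-enyl)phenyl]-2-(4-methylphenylsulfonyl)ethoxy}-4-(triisopropylsilyloxy)benzaldehyde (racemic) | COc1cc(O)c(C(COc2cc(O[Si](C(C)C)(C(C)C)C(C)C)ccc2C=O)S(=O)(=O)c2ccc(C)cc2)cc1CC=C(C)C
A3 | alternative 1 | 2-{2-[4-methoxy-3-(3-methylbut-2-enyl)-6-oxocyclohexa-2,4-dien-1-ylidene]ethoxy}-4-(triisopropylsilyloxy)benzaldehyde | COC1=CC(=O)C(=CCOc2cc(O[Si](C(C)C)(C(C)C)C(C)C)ccc2C=O)C=C1CC=C(C)C
A4 | alternative 2 | (3S,4R)-4'-methoxy-5'-(3-methylbut-2-enyl)-7,2'-bis(triisopropylsilyloxy)-4-(trimethylsilyloxy)isoflavan (3,4-trans) | COc1cc(O[Si](C(C)C)(C(C)C)C(C)C)c([C@H]2COc3cc(O[Si](C(C)C)(C(C)C)C(C)C)ccc3[C@@H]2O[Si](C)(C)C)cc1CC=C(C)C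
A5 | alternative 2 | [3-(triisopropylsilyloxy)phenoxy]methyl acetate | CC(=O)OCOc1cccc(O[Si](C(C)C)(C(C)C)C(C)C)c1
A6 | alternative 2 | {(E)-2-[4-methoxy-5-(3-methylbut-2-enyl)-2-(triisopropylsilyloxy)phenyl]ethenyloxy}trimethylsilane | COc1cc(O[Si](C(C)C)(C(C)C)C(C)C)c(/C=C/O[Si](C)(C)C)cc1CC=C(C)C
A7 | alternative 3 | (3S)-4'-methoxy-7,2'-bis(methoxymethoxy)-5'-(3-methylbut-2-enyl)isoflavanone | COc1cc(OCOC)c([C@H]2COc3cc(OCOC)ccc3C2=O)cc1CC=C(C)C
A8 | alternative 3 | 1-[2-hydroxy-4-(methoxymethoxy)phenyl]-2-[4-methoxy-2-(methoxymethoxy)-5-(3-methylbut-2-enyl)phenyl]prop-2-en-1-one | COCOc1ccc(C(=O)C(=C)c2cc(CC=C(C)C)c(OC)cc2OCOC)c(O)c1
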